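## Retrosynthetic overview
1. The target comes from the (S)-furylic pinacol boronic ester by C–B to C–OH oxidation with retention, as the last step.
2. Key step: one enantioselective three-component conjunctive cross-coupling joins 3-furyllithium, vinyl-B(pin) and an (E)-alkenyl bromide (C3–C17). It forms furyl–C1, C2–C3 and the C1 stereocentre together. This replaces the usual furyl-metal/aldehyde or acyl-anion/farnesyl halide route with later ketone reduction.
3. The alkenyl bromide comes from a terminal alkyne by Zr-catalysed methylalumination/bromination, which sets the C3=C4 E alkene. The C14 ketone comes from oxidation of a carbinol.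
4. C13–C14 comes from an alpha-selective allylbarium addition to isovaleraldehyde. The allylic chloride comes from SeO2 oxidation of an enyne made from geranyl bromide and lithiated 1-(trimethylsilyl)propyne (C5–C6). Geranyl supplies the other two E alkenes.
5. No ring is formed; the furan is bought as 3-bromofuran.

Assumption: the SMILES reads as the S carbinol with three E alkenes. With the catalyst of step 8, aryl-migrating model cases give R carbinols from the (Sp,Sp)-ligand, so the (Rp,Rp)-antipode is used here and the sense is checked by Mosher ester analysis of the final alcohol.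

Skeleton locants used in the overview and the Why lines: C1 is the carbinol carbon, C14 the ketone carbon and C17 the chain end. The systematic names count from the other end.

## Route

Step 1
Reactants: 1 geranyl bromide [(2E)-1-bromo-3,7-dimethylocta-2,6-diene]; 2 1-(trimethylsilyl)propyne
Product: 4 [(5E)-6,10-dimethylundeca-5,9-dien-1-yn-1-yl]trimethylsilane, via lithiated silylpropyne 3 (not isolated)
Conditions: 2 (1.2 equiv), n-BuLi, THF, −20 °C, 1 h; then 1, −78 °C to rt
Reagents that add atoms: none
Why: Corey-type propargylation: the propargylic lithium reagent 3, held in its alkynyl form by the silyl cap, displaces the primary allylic bromide by direct SN2 attack, so no allene and no allylic transposition arise, the geranyl E alkene is carried over unchanged, and the silyl group keeps the alkyne C–H masked for steps 2 to 4.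

Step 2
Reactants: 4 silyl dienyne
Product: 5 (2E,6E)-2,6-dimethyl-11-(trimethylsilyl)undeca-2,6-dien-10-yn-1-ol
Conditions: SeO2 (0.15 equiv), salicylic acid (0.1 equiv), t-BuOOH (2.5 equiv), CH2Cl2, 0 °C to rt, stopped at about 70% conversion (4 recycled)
Reagents that add atoms: selenium dioxide, O=[Se]=O (oxygen carrier); tert-butyl hydroperoxide, CC(C)(C)OO (terminal oxygen source)
Why: Riley (Sharpless catalytic) allylic oxidation: the ene reaction of SeO2 at the least hindered, terminal isopropylidene group followed by a [2,3]-sigmatropic shift oxidises only the methyl group trans to the chain and so gives the E allylic alcohol, while partial conversion limits attack at the internal alkene and the propargylic CH2.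

Step 3
Reactants: 5 allylic alcohol
Product: 6 [(5E,9E)-11-chloro-6,10-dimethylundeca-5,9-dien-1-yn-1-yl]trimethylsilane
Conditions: PPh3 (1.3 equiv), CCl4, reflux, 2 h
Reagents that add atoms: carbon tetrachloride, ClC(Cl)(Cl)Cl
Why: Appel reaction: chloride displaces the alkoxyphosphonium leaving group by SN2 under neutral conditions, which is the standard way to make geranyl-type primary chlorides without allylic shift or E/Z loss, and the silylalkyne is inert.

Step 4
Reactants: 6 allylic chloride; 7 isovaleraldehyde (3-methylbutanal)
Product: 9 (6E,10E)-2,6,10-trimethyl-15-(trimethylsilyl)pentadeca-6,10-dien-14-yn-4-ol (racemic carbinol), via allylbarium chloride 8 (not isolated)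
Conditions: Li, biphenyl, THF, rt; BaI2, THF, rt (activated zerovalent barium); 6, −78 °C, 20 min; 7, −78 °C, 30 min; 1 M HCl
Reagents that add atoms: none
Why: Yamamoto-type allylbarium addition: activated zerovalent barium inserts into the allylic C–Cl bond at −78 °C to give a sigma-bound, configurationally stable allylbarium that attacks the aldehyde through its alpha carbon (C13), giving the linear homoallylic alcohol with the E alkene retained instead of the branched product of Mg, Zn or Cr reagents; the new carbinol centre is racemic on purpose because step 7 erases it.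

Step 5
Reactants: 9 silyl alkynol
Product: 10 (6E,10E)-2,6,10-trimethylpentadeca-6,10-dien-14-yn-4-ol (racemic carbinol)
Conditions: K2CO3 (0.2 equiv), MeOH, rt, 3 h
Reagents that add atoms: none
Why: Base-catalysed protodesilylation: methoxide attacks silicon and releases the acetylide, which methanol protonates, and nothing else in 9 reacts with K2CO3 in MeOH.

Step 6
Reactants: 10 terminal alkynol
Product: 12 (6E,10E,14E)-15-bromo-2,6,10,14-tetramethylpentadeca-6,10,14-trien-4-ol (racemic carbinol), via alkenyldimethylalane 11 (not isolated)
Conditions: AlMe3 (3.5 equiv), Cp2ZrCl2 (0.25 equiv), CH2Cl2, 0 °C to rt, 12 h; then NBS (2 equiv), THF, −30 to 0 °C; H2O quench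
Reagents that add atoms: trimethylaluminium, C[Al](C)C (adds CH3); N-bromosuccinimide, O=C1CCC(=O)N1Br (adds Br)
Why: Negishi zirconium-catalysed carboalumination: after the hydroxyl group is masked in the flask as its dimethylaluminium alkoxide, Me–Al adds syn across the terminal alkyne with methyl at the internal carbon, which fixes the C3=C4 E geometry, and bromodealumination with NBS occurs with retention and faster than NBS attacks the isolated trisubstituted alkenes at low temperature.

Step 7
Reactants: 12 bromo trienol
Product: 13 (6E,10E,14E)-15-bromo-2,6,10,14-tetramethylpentadeca-6,10,14-trien-4-one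
Conditions: Dess–Martin periodinane (1.3 equiv), NaHCO3, CH2Cl2, 0 °C to rt, 1 h
Reagents that add atoms: none
Why: Dess–Martin oxidation: ligand exchange at iodine and intramolecular proton removal work at neutral pH under bicarbonate buffer, so the beta,gamma-alkene does not slide into conjugation and the alkenyl bromide is untouched.

Step 8
Reactants: 13 bromo trienone; 14 3-bromofuran; 15 vinylboronic acid pinacol ester
Product: 18 (6E,10E,14E,17S)-17-(furan-3-yl)-2,6,10,14-tetramethyl-17-(4,4,5,5-tetramethyl-1,3,2-dioxaborolan-2-yl)heptadeca-6,10,14-trien-4-one, via furan-3-yllithium 16 (not isolated), via lithium furyl(vinyl)pinacolatoborate 17 (not isolated)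
Conditions: 14 (1.3 equiv), n-BuLi, Et2O, −78 °C, 30 min; 15 (1.3 equiv), −78 °C to rt; evaporate; 13, Pd(OAc)2 (3 mol %), (Rp,Rp)-1,1'-bis[bis(4-methoxy-3,5-dimethylphenyl)phosphino]-2,2'-bis[(S)-α-(dimethylamino)benzyl]ferrocene (C64H74FeN2O4P2, 3.6 mol %), KOSO2CF3 (2 equiv), THF, 60 °C, 15 h
Reagents that add atoms: none
Why: Enantioselective palladium-catalysed conjunctive cross-coupling (a three-component 1,2-metallate-shift coupling): zerovalent palladium inserts into the C–Br bond of 13 with retention, KOSO2CF3 strips bromide as insoluble KBr, the resulting cationic divalent alkenylpalladium binds one face of the vinyl group of 17 and triggers anti migration of the furyl group from boron to C1, and reductive elimination closes C2–C3, so the chiral diphosphine alone sets the S centre while the tetracoordinate borate is too weak a nucleophile and base to touch the ketone.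

Step 9
Reactants: 18 (S)-boronic ester
Product: 19 (6E,10E,14E,17S)-17-(furan-3-yl)-17-hydroxy-2,6,10,14-tetramethylheptadeca-6,10,14-trien-4-one (target)
Conditions: 30% aq H2O2, NaH2PO4/Na2HPO4 buffer (pH 7), THF, 0 °C to rt, 4 h
Reagents that add atoms: hydrogen peroxide, OO
Why: Boronic ester oxidation: hydroperoxide adds to boron and C1 migrates from boron to oxygen with retention, so S is kept, and the neutral buffer avoids enolisation of the beta,gamma-unsaturated ketone while furan and alkenes are inert to uncatalysed H2O2.

## Compound list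
1 | geranyl bromide, (2E)-1-bromo-3,7-dimethylocta-2,6-diene | CC(C)=CCC/C(C)=C/CBr | starting material
2 | 1-(trimethylsilyl)propyne | CC#C[Si](C)(C)C | starting material
3 | [3-(trimethylsilyl)prop-2-yn-1-yl]lithium | [Li]CC#C[Si](C)(C)C | intermediate
4 | [(5E)-6,10-dimethylundeca-5,9-dien-1-yn-1-yl]trimethylsilane | C[Si](C)(C)C#CCC/C=C(\C)CCC=C(C)C | intermediate
5 | (2E,6E)-2,6-dimethyl-11-(trimethylsilyl)undeca-2,6-dien-10-yn-1-ol | C[Si](C)(C)C#CCC/C=C(\C)CC/C=C(\C)CO | intermediate
6 | [(5E,9E)-11-chloro-6,10-dimethylundeca-5,9-dien-1-yn-1-yl]trimethylsilane | C[Si](C)(C)C#CCC/C=C(\C)CC/C=C(\C)CCl | intermediate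
7 | isovaleraldehyde (3-methylbutanal) | CC(C)CC=O | starting material
8 | [(2E,6E)-2,6-dimethyl-11-(trimethylsilyl)undeca-2,6-dien-10-yn-1-yl]barium chloride | C[Si](C)(C)C#CCC/C=C(\C)CC/C=C(\C)C[Ba]Cl | intermediate
9 | (6E,10E)-2,6,10-trimethyl-15-(trimethylsilyl)pentadeca-6,10-dien-14-yn-4-ol, racemic carbinol | C[Si](C)(C)C#CCC/C=C(\C)CC/C=C(\C)CC(O)CC(C)C | intermediate
10 | (6E,10E)-2,6,10-trimethylpentadeca-6,10-dien-14-yn-4-ol, racemic carbinol | C#CCC/C=C(\C)CC/C=C(\C)CC(O)CC(C)C | intermediate
11 | (E)-alkenyldimethylalane of 10, hydroxyl held as its dimethylaluminium alkoxide | C[Al](C)/C=C(\C)CC/C=C(\C)CC/C=C(\C)CC(O[Al](C)C)CC(C)C | intermediate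
12 | (6E,10E,14E)-15-bromo-2,6,10,14-tetramethylpentadeca-6,10,14-trien-4-ol, racemic carbinol | Br/C=C(\C)CC/C=C(\C)CC/C=C(\C)CC(O)CC(C)C | intermediate
13 | (6E,10E,14E)-15-bromo-2,6,10,14-tetramethylpentadeca-6,10,14-trien-4-one | Br/C=C(\C)CC/C=C(\C)CC/C=C(\C)CC(=O)CC(C)C | intermediate
14 | 3-bromofuran | Brc1ccoc1 | starting material
15 | vinylboronic acid pinacol ester (2-ethenyl-4,4,5,5-tetramethyl-1,3,2-dioxaborolane) | C=CB1OC(C)(C)C(C)(C)O1 | starting material
16 | furan-3-yllithium | [Li]c1ccoc1 | intermediate
17 | lithium ethenyl(furan-3-yl)(pinacolato)borate | [Li+].C=C[B-]1(c2ccoc2)OC(C)(C)C(C)(C)O1 | intermediate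
18 | (6E,10E,14E,17S)-17-(furan-3-yl)-2,6,10,14-tetramethyl-17-(4,4,5,5-tetramethyl-1,3,2-dioxaborolan-2-yl)heptadeca-6,10,14-trien-4-one | C/C(=C\CC/C(C)=C/C[C@H](B1OC(C)(C)C(C)(C)O1)c1ccoc1)CC/C=C(\C)CC(=O)CC(C)C | intermediate
19 | (6E,10E,14E,17S)-17-(furan-3-yl)-17-hydroxy-2,6,10,14-tetramethylheptadeca-6,10,14-trien-4-one | C/C(=C\CC/C(C)=C/C[C@H](O)c1ccoc1)CC/C=C(\C)CC(=O)CC(C)C | target

## Step count and risks
Total step count: 9. Longest linear sequence: 9 steps (1 to 19). Compounds 2, 7, 14 and 15 are bought and enter directly.

**Step 8 is the most likely to fail.**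
- Risks: the electron-rich furyl group may transfer directly to palladium (plain Suzuki product). Residual bromide may block the cationic palladium site. The doubly activated C13 methylene of 13 sits at 60 °C for hours. The level and sense of induction with a 3-furyl migrating group and a trisubstituted alkenyl bromide are untested.
- Fallback: it sets out from 12 together with 14 and 15 and comes back at 18. The stereocentre is set first on a small alkene by diboration, and C2–C3 is then made by a site-selective Suzuki coupling.
- Suzuki coupling of 14 with 15 (Pd(PPh3)4, K2CO3, THF/H2O, 60 °C) gives 3-ethenylfuran F1. Platinum-catalysed enantioselective diboration follows (Pt(dba)3, the antipode of the TADDOL-derived phenylphosphonite ligand that gives S, bis(pinacolato)diboron, THF, 60 °C). It gives the (S)-1,2-bis(boronic ester) F2, whose ee can be measured and upgraded early.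
- Only the primary C–B bond of F2 couples with the alkenyl bromide of 12 (Pd(OAc)2, 2-dicyclohexylphosphino-2',6'-diisopropoxybiphenyl, KOH, THF/H2O, 70 °C), giving the hydroxy boronic ester F3. The alcohol 12 is used rather than the ketone 13 because hot KOH would conjugate the enone. Dess–Martin oxidation of F3 (NaHCO3, CH2Cl2) gives 18, and step 9 follows unchanged.

**Step 4.**
- Risks: the result depends on the quality of the activated barium. Wurtz dimerisation of 6 and loss of alpha selectivity or E geometry follow if the allylbarium warms above −78 °C.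
- Fallback: it sets out from 6 and 7 and comes back at 9. The polarity is inverted, so the allyl unit stays the electrophile and the aldehyde becomes an acyl anion.
- Treating 7 with propane-1,3-dithiol and BF3·OEt2 gives 2-(2-methylpropyl)-1,3-dithiane F4. n-BuLi (THF, −30 °C) gives the 2-lithiodithiane F5, which displaces the chloride of 6 by SN2 to give the allylated dithiane F6. MeI and CaCO3 in aqueous MeCN unmask the silyl dienynone F7, and NaBH4 (MeOH, 0 °C) gives 9.

**Step 2.**
- Risks: the internal trisubstituted alkene and the propargylic CH2 compete with the terminal isopropylidene group, and over-oxidation to the enal lowers the yield.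
- Fallback: it sets out from 4 and comes back at 6, so step 3 is skipped. It replaces C–H oxidation with terminal-selective alkene functionalisation and an allylic transposition.
- NBS in aqueous THF at 0 °C attacks the exposed terminal alkene and gives the terminal bromohydrin F8. NaH (THF, 0 °C) closes the terminal epoxide F9 without touching the silylalkyne. Al(OiPr)3 (toluene, reflux) isomerises it to the secondary allylic alcohol F10. SOCl2 (Et2O, 0 °C) then delivers chloride with allylic shift (SNi') to give the E primary chloride 6.

## Further compounds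
F1 | step 8 | 3-ethenylfuran | C=Cc1ccoc1
F2 | step 8 | 2,2'-[(1S)-1-(furan-3-yl)ethane-1,2-diyl]bis(4,4,5,5-tetramethyl-1,3,2-dioxaborolane) | CC1(C)OB(C[C@H](B2OC(C)(C)C(C)(C)O2)c2ccoc2)OC1(C)C
F3 | step 8 | (6E,10E,14E,17S)-17-(furan-3-yl)-2,6,10,14-tetramethyl-17-(4,4,5,5-tetramethyl-1,3,2-dioxaborolan-2-yl)heptadeca-6,10,14-trien-4-ol, both epimers at C4 | C/C(=C\CC/C(C)=C/C[C@H](B1OC(C)(C)C(C)(C)O1)c1ccoc1)CC/C=C(\C)CC(O)CC(C)C
F4 | step 4 | 2-(2-methylpropyl)-1,3-dithiane | CC(C)CC1SCCCS1
F5 | step 4 | 2-lithio-2-(2-methylpropyl)-1,3-dithiane | [Li]C1(CC(C)C)SCCCS1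
F6 | step 4 | {(5E,9E)-6,10-dimethyl-11-[2-(2-methylpropyl)-1,3-dithian-2-yl]undeca-5,9-dien-1-yn-1-yl}trimethylsilane | C[Si](C)(C)C#CCC/C=C(\C)CC/C=C(\C)CC1(CC(C)C)SCCCS1
F7 | step 4 | (6E,10E)-2,6,10-trimethyl-15-(trimethylsilyl)pentadeca-6,10-dien-14-yn-4-one | C[Si](C)(C)C#CCC/C=C(\C)CC/C=C(\C)CC(=O)CC(C)C
F8 | step 2 | (6E)-3-bromo-2,6-dimethyl-11-(trimethylsilyl)undec-6-en-10-yn-2-ol, racemic | C[Si](C)(C)C#CCC/C=C(\C)CCC(Br)C(C)(C)O
F9 | step 2 | [(5E)-8-(3,3-dimethyloxiran-2-yl)-6-methyloct-5-en-1-yn-1-yl]trimethylsilane, racemic | C[Si](C)(C)C#CCC/C=C(\C)CCC1OC1(C)C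
F10 | step 2 | (6E)-2,6-dimethyl-11-(trimethylsilyl)undeca-1,6-dien-10-yn-3-ol, racemic | C[Si](C)(C)C#CCC/C=C(\C)CCC(O)C(C)=C
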